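Late in this flask the question is a ratio: what stands of the right-handed substrate against what stands of the left-handed substrate.

- Sunday's: left-handed substrate 0.80 M; right-handed substrate 0.80 M; coupling partner 3 equiv; protic impurity 0.40 M; free catalyst 3.5 mol%; run made earlier
- flask: left-handed substrate 0.80 M; coupling partner 3.00 equiv; protic impurity 0.400 M; free catalyst 7 mol%; right-handed substrate 0.80 M; time 40 min

- Sunday's (time / min: right-handed substrate / %, left-handed substrate / %): 0.333: 48.8, 40.5; 0.500: 45.4, 36.4; 0.667: 46.1, 31.7; 1.00: 41.8, 26.7; 1.50: 39.9, 23.3; 2.50: 35.4, 14.9; 4.00: 30.2, 8.9

(scatter of a reading: 1 percentage point)

- free catalyst is single-handed; left-handed substrate and right-handed substrate are mirror images of each other, charged as a racemate, each of them at the stated concentration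
- reactions considered so far: coupling partner + free catalyst + left-handed substrate -> free catalyst + left-handed product; coupling partner + free catalyst + right-handed substrate -> free catalyst + right-handed product; coupling partner + free catalyst -> spent catalyst; coupling partner + protic impurity -> quenched reagent; 2 coupling partner -> self-condensation product
- no earlier run changes the charge of free catalyst; that part of a forecast is a guess

* whether the excess of right-handed substrate over left-handed substrate among what is left of the two reaches 95% by 40 min (yes / no)
* the highest excess of right-handed substrate over left-handed substrate among what is left of the two up to 40 min

*Where is the zero of the scale?* Each hand starts at half of the two together. Two hands consumed alike keep the excess at zero at any time, and the factor below then equals one.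

*What measures the departure from it?* Sunday's run at 4.00 min gives 3.42 for the selectivity factor, the log of the fraction left of the left-handed substrate divided by the log of the fraction left of the right-handed substrate. Time drops out of it while both hands see the same catalyst and partner.

*One reading?* At 2.50 min Sunday's run gives 3.51, a close match given a scatter of 1 percentage point.

*And the new catalyst charge?* The flask has twice Sunday's catalyst. Both hands use that catalyst, so I expect a faster clock and the same factor, but that is a guess.

*What does the wanted excess require?* An excess of 95% means right-handed over left-handed by 39.0. Call minus the log of a hand's fraction left its exponent. By my reckoning the right-handed exponent must reach 1.51, which leaves 11.0% of the two charged as right-handed substrate.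

*Your weak spot?* Sunday's right-handed exponent stood lower than that, at 0.504 after 4.00 min, and I can't say how far the doubled flask goes by 40 min.

The forecast answers yes, with a top of 96.5%: “The right-handed exponent is then about 1.6”.

    coupling partner + free catalyst + left-handed substrate → free catalyst + left-handed product (k = 0.190 M⁻² s⁻¹)
    coupling partner + free catalyst + right-handed substrate → free catalyst + right-handed product (k = 0.0530 M⁻² s⁻¹)
    coupling partner + free catalyst → spent catalyst (k = 4.30 × 10⁻⁴ M⁻¹ s⁻¹)
    coupling partner + protic impurity → quenched reagent (k = 0.0130 M⁻¹ s⁻¹)
    2 coupling partner → self-condensation product (k = 1.10 × 10⁻⁴ M⁻¹ s⁻¹)

The flask answers yes, with a top excess of 99.8%. It passes 95% at 11.5 min, with 12.1% of the two charged standing as right-handed substrate, beside the reckoned 11.0%. At 40.0 min the right-handed substrate stands at 3.51%, for which the selectivity factor puts the left-handed substrate at 0.00562% and the excess at 99.7%.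

Readings and results come from a simulation with made-up constants; scatter was added.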